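**Retrosynthetic overview**
- The target is chrysin (5,7-dihydroxyflavone) with an (R)-1-methylpiperidin-2-yl group at C6 (piperidine atoms primed). The strategy rests on piperidine C2' being benzylic to ring-A carbon C6, which lies between the C5 and C7 oxygens. The C6–C2' unit can therefore be written as an ortho-quinone methide, and N1'–C2' as the bond made by conjugate amination.
- Disconnections: ring C (O1–C2 and C2–C3) to an ortho-hydroxyacetophenone and methyl benzoate; N-methyl to a methyl carbamate; N1'–C2' to an open-chain carbamate carbinol (asymmetric aza-Michael closure); C2'–C3' to an aldehyde and a 4-chlorobutyl Grignard reagent.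
- The three ring-A oxygens are kept different (free OH, OMe, OBn). Only the free ortho hydroxyl can give the methide, and the benzylated para oxygen later becomes O1, which places the piperidine at C6 and not at C8.
- Ring order: ring A is bought, the piperidine ring is closed in step 5, ring C in step 10; ring B arrives with methyl benzoate.

Key step: step 5

Assumption: the phosphoric acid is used as the enantiomer that leads to (2'R); the sense of induction must be established on the first run.

**Route**

Step 1
Reactants: 1 2,4-dihydroxy-6-methoxybenzaldehyde; 2 benzyl bromide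
Product: 3 4-(benzyloxy)-2-hydroxy-6-methoxybenzaldehyde
Conditions: BnBr (1.05 equiv), K2CO3 (1.1 equiv), acetone, rt
Reagents that add atoms: benzyl bromide BrCc1ccccc1
Why: Williamson etherification should be selective for the 4-hydroxyl, which is the more acidic and accessible phenol, while the 2-hydroxyl is held in a hydrogen-bonded chelate with the formyl group.

Step 2
Reactants: 3 4-(benzyloxy)-2-hydroxy-6-methoxybenzaldehyde; 4 1-bromo-4-chlorobutane
Product: 6 rac-1-[4-(benzyloxy)-2-hydroxy-6-methoxyphenyl]-5-chloropentan-1-ol, via 4-chlorobutylmagnesium bromide 5 (not isolated)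
Conditions: 4, Mg, THF, 0 °C to rt; then 3 (5 in 2.5 equiv), THF, −40 to 0 °C; aq. NH4Cl
Reagents that add atoms: 1-bromo-4-chlorobutane ClCCCCBr (as Grignard reagent 5, ClCCCC[Mg]Br)
Why: Mg inserts into the C–Br bond and leaves the C–Cl bond, the first equivalent of 5 deprotonates the phenol and the second adds to the aldehyde (Grignard addition); the carbinol is racemic, which does not matter because this centre is erased in step 5.

Step 3
Reactants: 6 rac-1-[4-(benzyloxy)-2-hydroxy-6-methoxyphenyl]-5-chloropentan-1-ol; 7 sodium azide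
Product: 8 rac-5-azido-1-[4-(benzyloxy)-2-hydroxy-6-methoxyphenyl]pentan-1-ol
Conditions: NaN3 (3 equiv), NaI (0.2 equiv), DMF, 50 °C
Reagents that add atoms: sodium azide [Na+].[N-]=[N+]=[N-]
Why: SN2 displacement of the primary chloride with iodide (Finkelstein) assistance; azide is too weak a base to form the phenoxide or alkoxide, so O-alkylation should not compete.

Step 4
Reactants: 8 rac-5-azido-1-[4-(benzyloxy)-2-hydroxy-6-methoxyphenyl]pentan-1-ol; 9 methyl chloroformate
Product: 12 methyl N-{5-[4-(benzyloxy)-2-hydroxy-6-methoxyphenyl]-5-hydroxypentyl}carbamate (racemic), via iminophosphorane 10 (not isolated), via primary amine 11 (not isolated)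
Conditions: PMe3 (1.2 equiv), THF/H2O, rt; then NaHCO3, ClCO2Me (1.05 equiv), 0 °C
Reagents that add atoms: methyl chloroformate COC(=O)Cl
Why: Staudinger reduction gives the amine under neutral conditions that spare the benzyl ether and the labile carbinol, and in the following Schotten–Baumann acylation the amine outcompetes the phenol and the secondary alcohol for one equivalent of chloroformate.

Step 5
Reactants: 12 methyl N-{5-[4-(benzyloxy)-2-hydroxy-6-methoxyphenyl]-5-hydroxypentyl}carbamate
Product: 14 methyl (R)-2-[4-(benzyloxy)-2-hydroxy-6-methoxyphenyl]piperidine-1-carboxylate, via ortho-quinone methide 13 (not isolated)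
Conditions: 3,3'-bis(2,4,6-triisopropylphenyl)-1,1'-binaphthalene-2,2'-diyl hydrogen phosphate (10 mol %, of the handedness required for (R)-14), 5 Å molecular sieves, toluene/CH2Cl2 (0.02 M), −20 °C
Reagents that add atoms: none
Why: Proposed new method: the phosphoric acid protonates the benzylic hydroxyl of 12, water leaves with push from the free 2-hydroxyl of the aryl ring (the other ortho oxygen is methylated and the para oxygen benzylated, so 13 is the only methide that can form), and the carbamate nitrogen adds to the exocyclic methide carbon, which restores the aromatic ring. The closest known reaction type is the chiral phosphoric acid-catalysed enantioselective conjugate addition of external nucleophiles to ortho-quinone methides generated in situ from ortho-hydroxybenzylic alcohols; a tethered carbamate nitrogen and an alkyl-substituted methide carbon have not been shown in this setting. The piperidine ring closes in the 6-exo-trig mode, N1' attacking the exocyclic carbon of the methide C=C. The C2' stereocentre is set by the chiral phosphate, which is expected to bridge the methide oxygen and the carbamate N–H and so to leave one face of the planar methide open, while the racemic carbinol centre of 12 is erased on ionisation and has no say. The step needs enantiofacial selectivity and N- over O-attack of the carbamate: the first rests on the catalyst and on a single methide geometry (chain on the carbonyl side, away from the aryl 6-methoxy group), the second on ring size, since attack through the carbamate oxygen would close an eight-membered ring. High dilution, molecular sieves and low temperature should hold back methide dimerisation, tautomerisation to the vinylphenol and acid-catalysed reopening of the product.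

Step 6
Reactants: 14 methyl (R)-2-[4-(benzyloxy)-2-hydroxy-6-methoxyphenyl]piperidine-1-carboxylate; 15 iodomethane
Product: 16 methyl (R)-2-[4-(benzyloxy)-2,6-dimethoxyphenyl]piperidine-1-carboxylate
Conditions: MeI (3 equiv), K2CO3, acetone, rt, directly after step 5
Reagents that add atoms: iodomethane CI
Why: Williamson O-methylation of the remaining phenol; once both ortho oxygens are alkylated, C2' can no longer ionise through an ortho-quinone methide, which locks the configuration set in step 5.

Step 7
Reactants: 16 methyl (R)-2-[4-(benzyloxy)-2,6-dimethoxyphenyl]piperidine-1-carboxylate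
Product: 17 (R)-2-[4-(benzyloxy)-2,6-dimethoxyphenyl]-1-methylpiperidine
Conditions: LiAlH4 (4 equiv), THF, reflux; aq. NaOH work-up
Reagents that add atoms: none
Why: LiAlH4 reduction of a carbamate to the N-methyl amine (hydride addition, loss of methoxide, reduction of the iminium ion); the aryl ethers are inert and C2' has no pathway for epimerisation under hydride.

Step 8
Reactants: 17 (R)-2-[4-(benzyloxy)-2,6-dimethoxyphenyl]-1-methylpiperidine
Product: 18 3,5-dimethoxy-4-[(2R)-1-methylpiperidin-2-yl]phenol
Conditions: H2 (1 atm), 10% Pd/C, EtOAc/MeOH, rt, stopped at one equivalent of H2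
Reagents that add atoms: none
Why: Catalytic hydrogenolysis of the aryl benzyl ether, which should be much faster than cleavage of the ring C2'–N bond, shielded as it is by the two ortho methoxy groups.

Step 9
Reactants: 18 3,5-dimethoxy-4-[(2R)-1-methylpiperidin-2-yl]phenol; 19 acetic anhydride
Product: 21 1-{6-hydroxy-2,4-dimethoxy-3-[(2R)-1-methylpiperidin-2-yl]phenyl}ethan-1-one, via aryl acetate 20 (not isolated)
Conditions: Ac2O (3 equiv), BF3·OEt2 (5 equiv), CH2Cl2, 0 °C to rt; then aq. Na2CO3, MeOH
Reagents that add atoms: acetic anhydride CC(=O)OC(C)=O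
Why: O-acetylation followed by BF3-promoted Fries rearrangement (Friedel–Crafts acylation) puts the acetyl group ortho to the hydroxyl that was benzylated, the two open ring positions being equivalent, and the difluoroboron chelate of the ortho-hydroxy ketone protects the neighbouring methyl ether; this fixes the later O1 para to the piperidine-bearing carbon.

Step 10
Reactants: 21 1-{6-hydroxy-2,4-dimethoxy-3-[(2R)-1-methylpiperidin-2-yl]phenyl}ethan-1-one; 22 methyl benzoate
Product: 24 5,7-dimethoxy-6-[(2R)-1-methylpiperidin-2-yl]-2-phenyl-4H-chromen-4-one, via diketone 23 (not isolated)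
Conditions: NaH (5 equiv), PhCO2Me (2 equiv), DMF, 0 °C to rt; then conc. HCl, AcOH, 60 °C; aq. Na2CO3 work-up
Reagents that add atoms: methyl benzoate COC(=O)c1ccccc1
Why: Crossed Claisen condensation of the ketone enolate with the non-enolisable ester gives the 1,3-diketone, and acid then closes the pyranone by attack of the phenol on the benzoyl carbonyl and loss of water (ester variant of the Baker–Venkataraman flavone synthesis).

Step 11
Reactants: 24 5,7-dimethoxy-6-[(2R)-1-methylpiperidin-2-yl]-2-phenyl-4H-chromen-4-one
Product: 25 5,7-dihydroxy-6-[(2R)-1-methylpiperidin-2-yl]-2-phenyl-4H-chromen-4-one (target)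
Conditions: BBr3 (6 equiv), CH2Cl2, −78 °C to rt; H2O, then aq. NaHCO3 to pH 8
Reagents that add atoms: none
Why: Lewis-acid ether cleavage, in which BBr3 binds the methoxy oxygens and bromide removes the methyl groups by SN2 (the C5 ether assisted by the C4 carbonyl); the cold, non-protic medium should avoid pyranone ring opening (Wessely–Moser isomerisation) and ionisation at C2'.

**Compound list**
1 | 2,4-dihydroxy-6-methoxybenzaldehyde | COc1cc(O)cc(O)c1C=O | starting material
2 | benzyl bromide | BrCc1ccccc1 | starting material
3 | 4-(benzyloxy)-2-hydroxy-6-methoxybenzaldehyde | COc1cc(OCc2ccccc2)cc(O)c1C=O | intermediate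
4 | 1-bromo-4-chlorobutane | ClCCCCBr | starting material
5 | 4-chlorobutylmagnesium bromide | ClCCCC[Mg]Br | intermediate
6 | rac-1-[4-(benzyloxy)-2-hydroxy-6-methoxyphenyl]-5-chloropentan-1-ol | COc1cc(OCc2ccccc2)cc(O)c1C(O)CCCCCl | intermediate
7 | sodium azide | [Na+].[N-]=[N+]=[N-] | starting material
8 | rac-5-azido-1-[4-(benzyloxy)-2-hydroxy-6-methoxyphenyl]pentan-1-ol | COc1cc(OCc2ccccc2)cc(O)c1C(O)CCCCN=[N+]=[N-] | intermediate
9 | methyl chloroformate | COC(=O)Cl | starting material
10 | rac-1-[4-(benzyloxy)-2-hydroxy-6-methoxyphenyl]-5-[(trimethyl-λ5-phosphanylidene)amino]pentan-1-ol (iminophosphorane) | COc1cc(OCc2ccccc2)cc(O)c1C(O)CCCCN=P(C)(C)C | intermediate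
11 | rac-5-amino-1-[4-(benzyloxy)-2-hydroxy-6-methoxyphenyl]pentan-1-ol | COc1cc(OCc2ccccc2)cc(O)c1C(O)CCCCN | intermediate
12 | methyl N-{5-[4-(benzyloxy)-2-hydroxy-6-methoxyphenyl]-5-hydroxypentyl}carbamate (racemic) | COC(=O)NCCCCC(O)c1c(O)cc(OCc2ccccc2)cc1OC | intermediate
13 | methyl N-{5-[4-(benzyloxy)-2-methoxy-6-oxocyclohexa-2,4-dien-1-ylidene]pentyl}carbamate (ortho-quinone methide) | COC(=O)NCCCCC=C1C(=O)C=C(OCc2ccccc2)C=C1OC | intermediate
14 | methyl (R)-2-[4-(benzyloxy)-2-hydroxy-6-methoxyphenyl]piperidine-1-carboxylate | COC(=O)N1CCCC[C@@H]1c1c(O)cc(OCc2ccccc2)cc1OC | intermediate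
15 | iodomethane | CI | starting material
16 | methyl (R)-2-[4-(benzyloxy)-2,6-dimethoxyphenyl]piperidine-1-carboxylate | COC(=O)N1CCCC[C@@H]1c1c(OC)cc(OCc2ccccc2)cc1OC | intermediate
17 | (R)-2-[4-(benzyloxy)-2,6-dimethoxyphenyl]-1-methylpiperidine | CN1CCCC[C@@H]1c1c(OC)cc(OCc2ccccc2)cc1OC | intermediate
18 | 3,5-dimethoxy-4-[(2R)-1-methylpiperidin-2-yl]phenol | CN1CCCC[C@@H]1c1c(OC)cc(O)cc1OC | intermediate
19 | acetic anhydride | CC(=O)OC(C)=O | starting material
20 | 3,5-dimethoxy-4-[(2R)-1-methylpiperidin-2-yl]phenyl acetate | CN1CCCC[C@@H]1c1c(OC)cc(OC(C)=O)cc1OC | intermediate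
21 | 1-{6-hydroxy-2,4-dimethoxy-3-[(2R)-1-methylpiperidin-2-yl]phenyl}ethan-1-one | CN1CCCC[C@@H]1c1c(OC)cc(O)c(C(C)=O)c1OC | intermediate
22 | methyl benzoate | COC(=O)c1ccccc1 | starting material
23 | 1-{6-hydroxy-2,4-dimethoxy-3-[(2R)-1-methylpiperidin-2-yl]phenyl}-3-phenylpropane-1,3-dione | CN1CCCC[C@@H]1c1c(OC)cc(O)c(C(=O)CC(=O)c2ccccc2)c1OC | intermediate
24 | 5,7-dimethoxy-6-[(2R)-1-methylpiperidin-2-yl]-2-phenyl-4H-chromen-4-one | CN1CCCC[C@@H]1c1c(OC)cc2oc(-c3ccccc3)cc(=O)c2c1OC | intermediate
25 | 5,7-dihydroxy-6-[(2R)-1-methylpiperidin-2-yl]-2-phenyl-4H-chromen-4-one | CN1CCCC[C@@H]1c1c(O)cc2oc(-c3ccccc3)cc(=O)c2c1O | target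

**Step count**
Total: 11 steps. Longest linear sequence: 11 steps (from 1).

**Steps most likely to fail**

1. Step 5 (proposed new method). The trioxygenated methide is strongly stabilised and may react through a loose ion pair with poor facial selectivity. The alkyl-substituted methide may also tautomerise to the vinylphenol or dimerise, and acid-catalysed reopening of the product may erode the enantiomeric purity.
Fallback (known auxiliary chemistry, from 3 back to 17): 3 is O-methylated (MeI, K2CO3) to 4-(benzyloxy)-2,6-dimethoxybenzaldehyde F1. Condensation with (S)-2-methylpropane-2-sulfinamide and Ti(OEt)4 in THF should give the (S,E)-N-sulfinyl imine F2. Addition of Grignard reagent 5 in CH2Cl2 at −48 °C should give (S)-N-[(1R)-1-[4-(benzyloxy)-2,6-dimethoxyphenyl]-5-chloropentyl]-2-methylpropane-2-sulfinamide F3. The cyclic magnesium-chelate model predicts the (R) carbon centre from the (S) sulfur centre; the diastereomers are separable, and the (R) sulfinamide is used if the sense proves opposite. NaH in DMF then closes the ring by N-alkylation to (R)-2-[4-(benzyloxy)-2,6-dimethoxyphenyl]-1-[(S)-tert-butylsulfinyl]piperidine F4. Brief HCl/MeOH at 0 °C removes the auxiliary to give (R)-2-[4-(benzyloxy)-2,6-dimethoxyphenyl]piperidine F5, and reductive methylation (aq. CH2O, NaBH(OAc)3) leads to 17.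

2. Step 9. Under the Lewis acid the boron-bound amine may depart from the electron-rich benzylic carbon and re-close, which would racemise C2'. The hindered methyl ether next to the new ketone may also be cleaved, which would blur the later choice between C6 and C8 substitution.
Fallback (from 18 back to 21): the acetyl group is introduced without a Lewis acid. Bromination of 18 with NBS, the amine being protonated by one equivalent of TFA (MeCN, −20 °C), should give 2-bromo-3,5-dimethoxy-4-[(2R)-1-methylpiperidin-2-yl]phenol F6. Stille coupling with tributyl(1-ethoxyvinyl)stannane (Pd(PPh3)4, toluene, 100 °C) should give 2-(1-ethoxyvinyl)-3,5-dimethoxy-4-[(2R)-1-methylpiperidin-2-yl]phenol F7. Brief hydrolysis of the enol ether with dilute aqueous HCl at rt gives 21.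

3. Step 3. The free ortho-hydroxybenzylic carbinol may lose water on warming in DMF, and the resulting methide may be trapped by azide or phenol or may oligomerise. The hydroxyl may also displace the chloride to form a 2-aryltetrahydropyran. The same lability calls for buffered work-up and base-washed silica for 6, 8 and 12.
Fallback (from 3 back to 12): the ortho phenol is masked through the nucleophilic steps. Allylation of 3 (allyl bromide, K2CO3, DMF) gives 2-(allyloxy)-4-(benzyloxy)-6-methoxybenzaldehyde F8. Addition of 5 gives rac-1-[2-(allyloxy)-4-(benzyloxy)-6-methoxyphenyl]-5-chloropentan-1-ol F9, and NaN3/NaI in DMF gives rac-1-[2-(allyloxy)-4-(benzyloxy)-6-methoxyphenyl]-5-azidopentan-1-ol F10. PMe3/H2O gives rac-5-amino-1-[2-(allyloxy)-4-(benzyloxy)-6-methoxyphenyl]pentan-1-ol F11, which is acylated in the same flask with ClCO2Me/NaHCO3 to methyl N-{5-[2-(allyloxy)-4-(benzyloxy)-6-methoxyphenyl]-5-hydroxypentyl}carbamate F12. Neutral deallylation (Pd(PPh3)4, morpholine, THF, rt) then releases 12 just before the key step.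

**Further compounds**
F1 | step 5 | 4-(benzyloxy)-2,6-dimethoxybenzaldehyde | COc1cc(OCc2ccccc2)cc(OC)c1C=O
F2 | step 5 | (S,E)-N-[4-(benzyloxy)-2,6-dimethoxybenzylidene]-2-methylpropane-2-sulfinamide | CC(C)(C)[S@](=O)/N=C/c1c(OC)cc(OCc2ccccc2)cc1OC
F3 | step 5 | (S)-N-[(1R)-1-[4-(benzyloxy)-2,6-dimethoxyphenyl]-5-chloropentyl]-2-methylpropane-2-sulfinamide | CC(C)(C)[S@](=O)N[C@H](CCCCCl)c1c(OC)cc(OCc2ccccc2)cc1OC
F4 | step 5 | (R)-2-[4-(benzyloxy)-2,6-dimethoxyphenyl]-1-[(S)-tert-butylsulfinyl]piperidine | CC(C)(C)[S@](=O)N1CCCC[C@@H]1c1c(OC)cc(OCc2ccccc2)cc1OC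
F5 | step 5 | (R)-2-[4-(benzyloxy)-2,6-dimethoxyphenyl]piperidine | N1CCCC[C@@H]1c1c(OC)cc(OCc2ccccc2)cc1OC
F6 | step 9 | 2-bromo-3,5-dimethoxy-4-[(2R)-1-methylpiperidin-2-yl]phenol | CN1CCCC[C@@H]1c1c(OC)cc(O)c(Br)c1OC
F7 | step 9 | 2-(1-ethoxyvinyl)-3,5-dimethoxy-4-[(2R)-1-methylpiperidin-2-yl]phenol | CN1CCCC[C@@H]1c1c(OC)cc(O)c(C(=C)OCC)c1OC
F8 | step 3 | 2-(allyloxy)-4-(benzyloxy)-6-methoxybenzaldehyde | COc1cc(OCc2ccccc2)cc(OCC=C)c1C=O
F9 | step 3 | rac-1-[2-(allyloxy)-4-(benzyloxy)-6-methoxyphenyl]-5-chloropentan-1-ol | COc1cc(OCc2ccccc2)cc(OCC=C)c1C(O)CCCCCl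
F10 | step 3 | rac-1-[2-(allyloxy)-4-(benzyloxy)-6-methoxyphenyl]-5-azidopentan-1-ol | COc1cc(OCc2ccccc2)cc(OCC=C)c1C(O)CCCCN=[N+]=[N-]
F11 | step 3 | rac-5-amino-1-[2-(allyloxy)-4-(benzyloxy)-6-methoxyphenyl]pentan-1-ol | COc1cc(OCc2ccccc2)cc(OCC=C)c1C(O)CCCCN
F12 | step 3 | methyl N-{5-[2-(allyloxy)-4-(benzyloxy)-6-methoxyphenyl]-5-hydroxypentyl}carbamate | COC(=O)NCCCCC(O)c1c(OCC=C)cc(OCc2ccccc2)cc1OC
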